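The hexasubstituted central benzene (ring A: C1 OMe, C2 benzyl, C3 OH, C4 benzyl, C5 arylethyl, C6 benzyl) is disconnected at C4–C5 and C1–C6. The key step exploits the meta-dioxygenated C1–C4 segment, which maps onto a ketene-acetal diene, and the C5/C6 pair, which maps onto an alkyne. One Diels–Alder reaction between a 1,1-dimethoxy-3-silyloxy diene carrying both flanking benzyl groups and an aryl ynone forms both bonds, closes ring A and, by loss of methanol and of silicon, delivers the C1 methyl ether and the C3 phenol already differentiated. The ynone aroyl group steers the regiochemistry and is afterwards reduced to the C6 benzyl group.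

Key step: step 9

Remark: the target is achiral, so the only stereochemical demand is the Z geometry of the silyl enol ether in diene 9. All four free phenols are carried as benzyl ethers. A carboxylic acid or ester cannot be turned directly into a ketene dimethyl acetal, so that unit is built from the nitrile through a Pinner ortho ester.

Step 1
Reactants: 1 3-(4-hydroxyphenyl)propanenitrile
Product: 2 3-(4-benzyloxyphenyl)propanenitrile
Conditions: BnBr, K2CO3, acetone, reflux
Reagents that add atoms: benzyl bromide, BrCc1ccccc1
Why: Williamson ether synthesis, in which the phenoxide formed by K2CO3 is benzylated at oxygen while the nitrile and its weakly acidic α-CH2 stay untouched.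

Step 2
Reactants: 2 3-(4-benzyloxyphenyl)propanenitrile
Product: 4 3-(4-benzyloxyphenyl)-1,1,1-trimethoxypropane, via imidate hydrochloride 3 (not isolated)
Conditions: HCl (g), MeOH (1.1 equiv), Et2O, 0 °C; then MeOH (excess), hexane, rt
Reagents that add atoms: methanol, CO
Why: Pinner reaction, in which HCl-activated nitrile adds one methanol to give the imidate salt and alcoholysis of that salt with excess methanol should give the trimethyl ortho ester with precipitation of NH4Cl, the aryl benzyl ether being stable to anhydrous HCl at 0 °C.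

Step 3
Reactants: 4 3-(4-benzyloxyphenyl)-1,1,1-trimethoxypropane
Product: 5 3-(4-benzyloxyphenyl)-1,1-dimethoxyprop-1-ene
Conditions: Me3SiOTf, iPr2NEt, CH2Cl2, −20 °C to rt; non-aqueous work-up
Reagents that add atoms: none
Why: Silyl-triflate-mediated elimination of methanol from an ortho ester (the acetal-to-enol-ether elimination at the ortho ester level), in which Me3SiOTf ionises one C–OMe bond to a dimethoxycarbenium ion that the hindered amine deprotonates at the only α-CH2 to give the ketene dimethyl acetal.

Step 4
Reactants: 6 3-(4-benzyloxyphenyl)propanoic acid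
Product: 7 3-(4-benzyloxyphenyl)propanoyl chloride
Conditions: (COCl)2, DMF (cat.), CH2Cl2, 0 °C to rt
Reagents that add atoms: oxalyl chloride, O=C(Cl)C(=O)Cl
Why: Acid chloride formation through the Vilsmeier-type chloroiminium species, which proceeds under neutral conditions with only gaseous by-products and leaves the benzyl ether alone.

Step 5
Reactants: 5 3-(4-benzyloxyphenyl)-1,1-dimethoxyprop-1-ene (2.1 equiv); 7 3-(4-benzyloxyphenyl)propanoyl chloride
Product: 8 2-(4-benzyloxybenzyl)-5-(4-benzyloxyphenyl)-1,1-dimethoxypent-1-en-3-one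
Conditions: Et2O, 0 °C to rt, no amine base
Reagents that add atoms: none
Why: C-acylation of a ketene acetal by an acid chloride, in which the nucleophilic β-carbon of 5 attacks the acyl chloride and the dialkoxycarbenium ion loses its α-proton to restore a push–pull ketene acetal, while the second equivalent of 5 takes up the HCl as methyl ester plus chloromethane so that no amine is present to turn 7 into a ketene.

Step 6
Reactants: 8 2-(4-benzyloxybenzyl)-5-(4-benzyloxyphenyl)-1,1-dimethoxypent-1-en-3-one
Product: 9 (3Z)-2-(4-benzyloxybenzyl)-5-(4-benzyloxyphenyl)-1,1-dimethoxy-3-(trimethylsilyloxy)penta-1,3-diene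
Conditions: LiN(iPr)2, THF, −78 °C; then Me3SiCl, −78 to 0 °C; pentane, filtration, used crude
Reagents that add atoms: chlorotrimethylsilane, C[Si](C)(C)Cl
Why: Kinetic α′-deprotonation of a vinylogous ester and O-silylation of the cross-conjugated enolate, in which C4 is the only acidic position and the Z enol ether should form because the CH2Ar group avoids 1,3-allylic strain with the fully substituted C2 and so sits cis to oxygen, the outside position of the s-cis diene.

Step 7
Reactants: 10 1-(trimethylsilyl)propyne; 11 3-benzyloxybenzyl bromide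
Product: 13 4-(3-benzyloxyphenyl)but-1-yne, via silylated alkyne 12 (not isolated)
Conditions: n-BuLi, THF, −78 °C; then 11, −78 °C to rt; then K2CO3 (cat.), MeOH, rt
Reagents that add atoms: none
Why: Propargylic lithiation of the silylpropyne and SN2 alkylation by the benzylic bromide, in which the silyl group blocks the acetylenic terminus and favours the alkyne over the allene, followed by base-catalysed methanolysis of the alkynyl C–Si bond (protodesilylation).

Step 8
Reactants: 13 4-(3-benzyloxyphenyl)but-1-yne; 14 4-benzyloxybenzoyl chloride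
Product: 15 1-(4-benzyloxyphenyl)-5-(3-benzyloxyphenyl)pent-2-yn-1-one
Conditions: PdCl2(PPh3)2 (2 mol%), CuI (4 mol%), Et3N, THF, rt
Reagents that add atoms: none
Why: Acyl Sonogashira coupling, in which the aroyl chloride adds oxidatively to zerovalent palladium, the copper acetylide formed with CuI and Et3N transmetalates, and reductive elimination gives the ynone at room temperature without decarbonylation.

Step 9
Reactants: 9 (3Z)-2-(4-benzyloxybenzyl)-5-(4-benzyloxyphenyl)-1,1-dimethoxy-3-(trimethylsilyloxy)penta-1,3-diene; 15 1-(4-benzyloxyphenyl)-5-(3-benzyloxyphenyl)pent-2-yn-1-one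
Product: 18 [4-hydroxy-2-methoxy-3,5-bis(4-benzyloxybenzyl)-6-[2-(3-benzyloxyphenyl)ethyl]phenyl](4-benzyloxyphenyl)methanone, via cyclohexadiene adduct 16 (not isolated), via aryl silyl ether 17 (not isolated)
Conditions: toluene (about 1 M), 110 °C, sealed tube; then 1 M HCl, THF, rt
Reagents that add atoms: none
Why: The electron-rich ketene-acetal diene 9 and the electron-poor ynone 15 should combine in a normal-demand Diels–Alder reaction (concerted but strongly asynchronous, or Michael-type addition followed by ring closure), with diene C4 bonding to the ynone β-carbon and the acetal carbon C1 bonding to the α-carbon. The closest known reaction type is the cycloaddition of 1,1-dialkoxy-3-silyloxy-1,3-dienes with acetylenic ketones and esters, which gives resorcinol monoalkyl ethers after loss of alcohol; a diene substituted at both C2 and C4 lies at the edge of that scope. Ring A is closed in the [4+2] mode with both new bonds (C4–C5 and C1–C6) formed in the cycloaddition, after which the 1,4-cyclohexadiene 16 loses methanol across C1 and C4 to give the aromatic silyl ether 17, and dilute HCl cleaves the aryl O–Si bond. No stereocenter is set, since the single sp3 CH of 16 forms as a racemate and is erased on aromatization. The step needs regioselectivity (arylethyl carbon next to C4, aroyl carbon next to C1), which the match between the large HOMO coefficient at C4 of the diene and the large LUMO coefficient at the ynone β-carbon should secure; it also needs a single elimination course, which follows because only the acetal carbon carries leaving groups, so one OMe stays at C1 and the silyl enol ether oxygen becomes the C3 phenol. The aroyl group supplies the activation that a dialkyl alkyne lacks, and the Z enol ether keeps CH2Ar outside the s-cis diene so that the reactive conformation stays accessible.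

Step 10
Reactants: 18 [4-hydroxy-2-methoxy-3,5-bis(4-benzyloxybenzyl)-6-[2-(3-benzyloxyphenyl)ethyl]phenyl](4-benzyloxyphenyl)methanone
Product: 19 2,4,6-tris(4-benzyloxybenzyl)-3-[2-(3-benzyloxyphenyl)ethyl]-5-methoxyphenol
Conditions: Et3SiH (excess), TFA, CH2Cl2, 0 °C to rt
Reagents that add atoms: none
Why: Ionic hydrogenation of an electron-rich diaryl ketone, in which the protonated carbonyl takes hydride to the benzhydrol and this ionises to a cation stabilised by the para-benzyloxyphenyl ring and the para C3–OH (quinone methide character) and takes a second hydride from the excess silane faster than it can be trapped by an arene.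

Step 11
Reactants: 19 2,4,6-tris(4-benzyloxybenzyl)-3-[2-(3-benzyloxyphenyl)ethyl]-5-methoxyphenol
Product: 20 2,4,6-tris(4-hydroxybenzyl)-3-[2-(3-hydroxyphenyl)ethyl]-5-methoxyphenol
Conditions: H2 (1 atm), Pd/C (10 wt%), EtOAc/MeOH, rt
Reagents that add atoms: none
Why: Catalytic hydrogenolysis of the four aryl benzyl ethers over palladium on carbon, under which the diarylmethane C–C bonds and the aryl methyl ether are inert.

Compound list
1 | 3-(4-hydroxyphenyl)propanenitrile | N#CCCc1ccc(O)cc1 | starting material
2 | 3-(4-benzyloxyphenyl)propanenitrile | N#CCCc1ccc(OCc2ccccc2)cc1 | intermediate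
3 | methyl 3-(4-benzyloxyphenyl)propanimidate hydrochloride (not isolated) | COC(=[NH2+])CCc1ccc(OCc2ccccc2)cc1.[Cl-] | intermediate
4 | 3-(4-benzyloxyphenyl)-1,1,1-trimethoxypropane | COC(OC)(OC)CCc1ccc(OCc2ccccc2)cc1 | intermediate
5 | 3-(4-benzyloxyphenyl)-1,1-dimethoxyprop-1-ene | COC(OC)=CCc1ccc(OCc2ccccc2)cc1 | intermediate
6 | 3-(4-benzyloxyphenyl)propanoic acid | OC(=O)CCc1ccc(OCc2ccccc2)cc1 | starting material
7 | 3-(4-benzyloxyphenyl)propanoyl chloride | O=C(Cl)CCc1ccc(OCc2ccccc2)cc1 | intermediate
8 | 2-(4-benzyloxybenzyl)-5-(4-benzyloxyphenyl)-1,1-dimethoxypent-1-en-3-one | COC(OC)=C(Cc1ccc(OCc2ccccc2)cc1)C(=O)CCc1ccc(OCc2ccccc2)cc1 | intermediate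
9 | (3Z)-2-(4-benzyloxybenzyl)-5-(4-benzyloxyphenyl)-1,1-dimethoxy-3-(trimethylsilyloxy)penta-1,3-diene | COC(OC)=C(Cc1ccc(OCc2ccccc2)cc1)/C(O[Si](C)(C)C)=C/Cc1ccc(OCc2ccccc2)cc1 | intermediate
10 | 1-(trimethylsilyl)propyne | CC#C[Si](C)(C)C | starting material
11 | 3-benzyloxybenzyl bromide | BrCc1cccc(OCc2ccccc2)c1 | starting material
12 | 4-(3-benzyloxyphenyl)-1-(trimethylsilyl)but-1-yne (not isolated) | C[Si](C)(C)C#CCCc1cccc(OCc2ccccc2)c1 | intermediate
13 | 4-(3-benzyloxyphenyl)but-1-yne | C#CCCc1cccc(OCc2ccccc2)c1 | intermediate
14 | 4-benzyloxybenzoyl chloride | O=C(Cl)c1ccc(OCc2ccccc2)cc1 | starting material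
15 | 1-(4-benzyloxyphenyl)-5-(3-benzyloxyphenyl)pent-2-yn-1-one | O=C(C#CCCc1cccc(OCc2ccccc2)c1)c1ccc(OCc2ccccc2)cc1 | intermediate
16 | racemic [3,5-bis(4-benzyloxybenzyl)-2-[2-(3-benzyloxyphenyl)ethyl]-6,6-dimethoxy-4-(trimethylsilyloxy)cyclohexa-1,4-dien-1-yl](4-benzyloxyphenyl)methanone (not isolated) | COC1(OC)C(Cc2ccc(OCc3ccccc3)cc2)=C(O[Si](C)(C)C)C(Cc2ccc(OCc3ccccc3)cc2)C(CCc2cccc(OCc3ccccc3)c2)=C1C(=O)c1ccc(OCc2ccccc2)cc1 | intermediate
17 | [2-methoxy-3,5-bis(4-benzyloxybenzyl)-6-[2-(3-benzyloxyphenyl)ethyl]-4-(trimethylsilyloxy)phenyl](4-benzyloxyphenyl)methanone (not isolated) | COc1c(Cc2ccc(OCc3ccccc3)cc2)c(O[Si](C)(C)C)c(Cc2ccc(OCc3ccccc3)cc2)c(CCc2cccc(OCc3ccccc3)c2)c1C(=O)c1ccc(OCc2ccccc2)cc1 | intermediate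
18 | [4-hydroxy-2-methoxy-3,5-bis(4-benzyloxybenzyl)-6-[2-(3-benzyloxyphenyl)ethyl]phenyl](4-benzyloxyphenyl)methanone | COc1c(Cc2ccc(OCc3ccccc3)cc2)c(O)c(Cc2ccc(OCc3ccccc3)cc2)c(CCc2cccc(OCc3ccccc3)c2)c1C(=O)c1ccc(OCc2ccccc2)cc1 | intermediate
19 | 2,4,6-tris(4-benzyloxybenzyl)-3-[2-(3-benzyloxyphenyl)ethyl]-5-methoxyphenol | COc1c(Cc2ccc(OCc3ccccc3)cc2)c(O)c(Cc2ccc(OCc3ccccc3)cc2)c(CCc2cccc(OCc3ccccc3)c2)c1Cc1ccc(OCc2ccccc2)cc1 | intermediate
20 | 2,4,6-tris(4-hydroxybenzyl)-3-[2-(3-hydroxyphenyl)ethyl]-5-methoxyphenol | COc1c(Cc2ccc(O)cc2)c(O)c(Cc2ccc(O)cc2)c(CCc2cccc(O)c2)c1Cc1ccc(O)cc1 | target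

Total step count: 11 steps.
Longest linear sequence: 8 steps (steps 1, 2, 3, 5, 6, 9, 10, 11).

Steps most likely to fail

Step 9. The cycloaddition may be too slow for a diene substituted at both C2 and C4, so that hydrolysis or thermal decay of the diene wins. Bond formation between the crowded acetal carbon and the aroyl-bearing alkyne carbon may also stall after the first (Michael-type) bond. The fallback sets out from alkyne 13 and diene 9 and comes back at 19. Alkyne 13 is lithiated and formylated (n-BuLi, THF, −78 °C; DMF; inverse quench into aqueous KH2PO4) to give 5-(3-benzyloxyphenyl)pent-2-ynal F1, a smaller and more electrophilic dienophile. This should undergo the same cycloaddition and aromatization with 9 (toluene, 60–80 °C; then dilute HCl) to give 4-hydroxy-2-methoxy-3,5-bis(4-benzyloxybenzyl)-6-[2-(3-benzyloxyphenyl)ethyl]benzaldehyde F2. Grignard addition of purchased 4-benzyloxyphenylmagnesium bromide (excess, since the phenol consumes one equivalent) should give racemic [4-hydroxy-2-methoxy-3,5-bis(4-benzyloxybenzyl)-6-[2-(3-benzyloxyphenyl)ethyl]phenyl](4-benzyloxyphenyl)methanol F3. Ionic hydrogenation of this benzhydrol (Et3SiH, TFA, CH2Cl2) then gives 19.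

Step 5. C-acylation of the β-substituted ketene acetal may be outrun by proton transfer, so that 5 is consumed as its methyl ester before the hindered, enolizable acid chloride 7 has reacted. The fallback sets out from 5 and comes back at 8, and it moves the construction of the C4–C5 bond to an enolate alkylation. Ketene acetal 5 is acylated with the unhindered acetyl chloride (2 equiv of 5, Et2O, no amine) to give 3-(4-benzyloxybenzyl)-4,4-dimethoxybut-3-en-2-one F4. The kinetic lithium dienolate of this vinylogous ester (LiN(iPr)2, THF, −78 °C) is then alkylated at the methyl carbon with purchased 4-benzyloxybenzyl bromide to give 8.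

Step 10. Hydride delivery to the shielded carbonyl may be slow. The benzhydryl cation could then be captured intramolecularly by the electron-rich 3-benzyloxyphenyl ring (seven-membered ring closure), or the acid could cause loss and migration of benzyl groups. The fallback sets out from 18 and comes back at the target 20 without any new isolated compound (F0). Hydrogenation over Pd/C in AcOH/EtOAc containing a little HCl under about 4 bar of H2 should cleave the four benzyl ethers and take the diaryl ketone through the benzhydrol to the methylene group by hydrogenolysis on the metal surface, so that no long-lived cation is formed.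

Further compounds
F1 | step 9 | 5-(3-benzyloxyphenyl)pent-2-ynal | O=CC#CCCc1cccc(OCc2ccccc2)c1
F2 | step 9 | 4-hydroxy-2-methoxy-3,5-bis(4-benzyloxybenzyl)-6-[2-(3-benzyloxyphenyl)ethyl]benzaldehyde | COc1c(Cc2ccc(OCc3ccccc3)cc2)c(O)c(Cc2ccc(OCc3ccccc3)cc2)c(CCc2cccc(OCc3ccccc3)c2)c1C=O
F3 | step 9 | racemic [4-hydroxy-2-methoxy-3,5-bis(4-benzyloxybenzyl)-6-[2-(3-benzyloxyphenyl)ethyl]phenyl](4-benzyloxyphenyl)methanol | COc1c(Cc2ccc(OCc3ccccc3)cc2)c(O)c(Cc2ccc(OCc3ccccc3)cc2)c(CCc2cccc(OCc3ccccc3)c2)c1C(O)c1ccc(OCc2ccccc2)cc1
F4 | step 5 | 3-(4-benzyloxybenzyl)-4,4-dimethoxybut-3-en-2-one | COC(OC)=C(Cc1ccc(OCc2ccccc2)cc1)C(C)=O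
F0 | step 10 | none | none
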